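Ring C is opened at its isolated carbonyl carbon: C4 lies between C4a of ring A and the C3–C2 unit that carries ring B, so it can enter as carbon monoxide. One palladium-mediated operation unites an ortho-iodophenol (iodine on the future C4a, free hydroxyl as the future O1), CO and a ring-B arylacetylene, creating C4a–C4, C4–C3 and O1–C2 and closing ring C as a protected luteolin. In the precursors benzyl ethers mask the hydroxyls that stay free (O5, O3') and methoxymethyl ethers those destined for sulfation (O7, O4'). C3 hydroxylation, acetal removal, exhaustive sulfation and hydrogenolysis then complete the target.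

Key step: step 7

Remark: the target is a planar, achiral flavonol, so no stereocentre has to be set; the name is read as quercetin 3,4',7-trisulfate.
Remark: the sulfate monoesters 16 and 17 are drawn as hydrogen sulfates to match the target string; they would be handled as their trisodium salts after Na+ exchange.

Step 1
Reactants: 1 phloroglucinol
Product: 2 5-(methoxymethoxy)benzene-1,3-diol
Conditions: MOMCl (1.0 equiv, slow addition), i-Pr2NEt (1.1 equiv), THF, 0 °C → rt; 1 used in threefold excess and washed out with water
Reagents that add atoms: chloromethyl methyl ether, COCCl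
Why: MOM protection (O-alkylation of a phenol by an α-chloro ether) in which the three hydroxyls are equivalent, so only the degree of alkylation has to be held at one, which the excess of the cheap, water-soluble triol should do.

Step 2
Reactants: 2 5-(methoxymethoxy)benzene-1,3-diol
Product: 3 2-iodo-5-(methoxymethoxy)benzene-1,3-diol
Conditions: I2 (1.0 equiv, slow addition), NaHCO3, THF/H2O, 0 °C
Reagents that add atoms: iodine, II
Why: Electrophilic aromatic iodination of the resorcinol phenoxide under bicarbonate, which, as for resorcinol itself, should go kinetically to C2 between the two hydroxyls (here also para to the MOM ether), while the buffer spares the acetal and suppresses acid-induced iodine migration.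

Step 3
Reactants: 3 2-iodo-5-(methoxymethoxy)benzene-1,3-diol
Product: 4 3-(benzyloxy)-2-iodo-5-(methoxymethoxy)phenol
Conditions: BnBr (1.0 equiv), K2CO3 (1.0 equiv), DMF, 0 °C → rt; recovered 3 recycled
Reagents that add atoms: benzyl bromide, BrCc1ccccc1
Why: Williamson ether synthesis on a diol whose two hydroxyls are equivalent by symmetry, so there is no regiochemical issue, and one equivalent of base and halide should alkylate the monoanion once, with diol and bis-ether separable by chromatography.

Step 4
Reactants: 5 3,4-dihydroxybenzaldehyde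
Product: 6 3-hydroxy-4-(methoxymethoxy)benzaldehyde
Conditions: MOMCl (1.05 equiv), K2CO3 (1.1 equiv), acetone, 0 °C → rt
Reagents that add atoms: chloromethyl methyl ether, COCCl
Why: Regioselective MOM etherification, because the 4-hydroxyl para to the formyl group is far more acidic than the 3-hydroxyl, so one equivalent of weak base should generate and alkylate only the 4-phenoxide.

Step 5
Reactants: 6 3-hydroxy-4-(methoxymethoxy)benzaldehyde
Product: 7 3-(benzyloxy)-4-(methoxymethoxy)benzaldehyde
Conditions: BnBr, K2CO3, DMF, rt → 50 °C
Reagents that add atoms: benzyl bromide, BrCc1ccccc1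
Why: Williamson ether synthesis on the one remaining phenol, under conditions to which the aldehyde and the MOM acetal are inert.

Step 6
Reactants: 7 3-(benzyloxy)-4-(methoxymethoxy)benzaldehyde
Product: 8 2-(benzyloxy)-4-ethynyl-1-(methoxymethoxy)benzene
Conditions: dimethyl (1-diazo-2-oxopropyl)phosphonate, K2CO3, MeOH, 0 °C → rt
Reagents that add atoms: dimethyl (1-diazo-2-oxopropyl)phosphonate, COP(=O)(OC)C(=[N+]=[N-])C(C)=O
Why: Seyferth–Gilbert homologation in its Ohira–Bestmann form, in which the diazomethylphosphonate anion made in the flask olefinates the non-enolisable aryl aldehyde and the diazoalkene loses N2 with a 1,2-hydride shift to the terminal alkyne, under mild base that both ethers tolerate.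

Step 7
Reactants: 4 3-(benzyloxy)-2-iodo-5-(methoxymethoxy)phenol; 8 2-(benzyloxy)-4-ethynyl-1-(methoxymethoxy)benzene (1.3 equiv); 9 carbon monoxide
Product: 12 3',5-di-O-benzyl-4',7-bis-O-(methoxymethyl)luteolin, via hydroxyaryl ynone 10 (not isolated), via diethylamino enone 11 (not isolated)
Conditions: PdCl2(dppf) (5 mol%), CO (20 bar), Et2NH (solvent), 120 °C, autoclave
Reagents that add atoms: diethylamine, CCNCC (held only in intermediate 11, released again on ring closure)
Why: Pd(0) inserts into the C–I bond of 4, CO insertion gives an aroylpalladium(II) iodide, and amine-assisted transfer of the acetylide of 8 followed by reductive elimination gives ortho-hydroxyaryl ynone 10; diethylamine then adds in conjugate fashion to give enaminone 11, whose phenolic oxygen attacks the amine-bearing β-carbon and expels the amine to leave flavone 12. The closest known reaction type is the palladium-catalysed carbonylative annulation of ortho-iodophenols with terminal alkynes in a secondary amine (a carbonylative Sonogashira coupling followed by amine-relayed cyclisation), which gives flavones and 2-substituted chromones. Ring C closes in a 6-endo mode (O1 onto C2) by addition–elimination, and no stereocentre is created. Two selectivities are needed: six-membered flavone rather than five-membered aurone, secured because the secondary amine converts the ynone into an enaminone that offers only its β-carbon to the phenol, and acetylide capture of the acylpalladium rather than amide formation, favoured by CO pressure, a bidentate phosphine and a slight excess of 8. The 5/7 oxygen pattern needs no control in this step, since iodine in 4 occupies the one carbon between the free hydroxyl and the benzyl ether, so benzyl ends at O5 and MOM at O7.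

Step 8
Reactants: 12 3',5-di-O-benzyl-4',7-bis-O-(methoxymethyl)luteolin
Product: 15 3',5-di-O-benzylquercetin, via flavone 2,3-epoxide 13 (not isolated), via bis-MOM flavonol 14 (not isolated)
Conditions: DMDO (acetone solution, excess, in portions), CH2Cl2, 0 °C → rt; evaporate; then HCl (1–2 M), MeOH/THF, 40–45 °C
Reagents that add atoms: dimethyldioxirane, CC1(C)OO1
Why: Dioxirane epoxidation of the C2=C3 enol-ether bond gives the racemic cis-fused epoxide (both centres become sp2 again, so no stereochemical issue), acid then opens it at the oxocarbenium-stabilised C2 with loss of H3 to the 3-hydroxyflavone, and the same acidic methanol cleaves the two MOM acetals by transacetalisation while the benzyl ethers should stay.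

Step 9
Reactants: 15 3',5-di-O-benzylquercetin
Product: 16 3',5-di-O-benzylquercetin 3,4',7-tris(hydrogen sulfate)
Conditions: SO3·NMe3 (4–5 equiv per OH), Et3N, DMF, 60 °C; then Na+ exchange and reversed-phase purification
Reagents that add atoms: sulfur trioxide–trimethylamine complex, C[N+](C)(C)S(=O)(=O)[O-]
Why: O-sulfation with an amine–sulfur trioxide complex, which needs no site selectivity because the only free hydroxyls are those at C3, C4' and C7, the 5- and 3'-oxygens being benzylated.

Step 10
Reactants: 16 3',5-di-O-benzylquercetin 3,4',7-tris(hydrogen sulfate)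
Product: 17 quercetin 3,4',7-trisulfate
Conditions: H2 (1 atm), 10% Pd/C, MeOH/H2O (NaHCO3-buffered), rt; filter, freeze-dry
Reagents that add atoms: none
Why: Catalytic hydrogenolysis of the two aryl benzyl ethers under neutral conditions, which aryl sulfate salts and the tetrasubstituted C2=C3 bond of the flavonol should survive.

Compound list
1 | phloroglucinol (benzene-1,3,5-triol) | Oc1cc(O)cc(O)c1 | starting material
2 | 5-(methoxymethoxy)benzene-1,3-diol | COCOc1cc(O)cc(O)c1 | intermediate
3 | 2-iodo-5-(methoxymethoxy)benzene-1,3-diol | COCOc1cc(O)c(I)c(O)c1 | intermediate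
4 | 3-(benzyloxy)-2-iodo-5-(methoxymethoxy)phenol | Oc1cc(OCOC)cc(OCc2ccccc2)c1I | intermediate
5 | 3,4-dihydroxybenzaldehyde | O=Cc1ccc(O)c(O)c1 | starting material
6 | 3-hydroxy-4-(methoxymethoxy)benzaldehyde | O=Cc1ccc(OCOC)c(O)c1 | intermediate
7 | 3-(benzyloxy)-4-(methoxymethoxy)benzaldehyde | O=Cc1ccc(OCOC)c(OCc2ccccc2)c1 | intermediate
8 | 2-(benzyloxy)-4-ethynyl-1-(methoxymethoxy)benzene | C#Cc1ccc(OCOC)c(OCc2ccccc2)c1 | intermediate
9 | carbon monoxide | [C-]#[O+] | starting material
10 | 1-[2-(benzyloxy)-6-hydroxy-4-(methoxymethoxy)phenyl]-3-[3-(benzyloxy)-4-(methoxymethoxy)phenyl]prop-2-yn-1-one | O=C(C#Cc1ccc(OCOC)c(OCc2ccccc2)c1)c1c(O)cc(OCOC)cc1OCc1ccccc1 | intermediate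
11 | (E)-1-[2-(benzyloxy)-6-hydroxy-4-(methoxymethoxy)phenyl]-3-[3-(benzyloxy)-4-(methoxymethoxy)phenyl]-3-(diethylamino)prop-2-en-1-one (drawn as E; the push–pull double bond is labile and either isomer can close) | CCN(CC)/C(=C/C(=O)c1c(O)cc(OCOC)cc1OCc1ccccc1)c1ccc(OCOC)c(OCc2ccccc2)c1 | intermediate
12 | 5-(benzyloxy)-2-[3-(benzyloxy)-4-(methoxymethoxy)phenyl]-7-(methoxymethoxy)-4H-chromen-4-one (3',5-di-O-benzyl-4',7-bis-O-(methoxymethyl)luteolin) | O=c1cc(-c2ccc(OCOC)c(OCc3ccccc3)c2)oc2cc(OCOC)cc(OCc3ccccc3)c12 | intermediate
13 | 2,3-epoxide of 12 (2,3-epoxyflavanone, cis-fused, racemic; one enantiomer drawn) | O=C1[C@H]2O[C@@]2(c2ccc(OCOC)c(OCc3ccccc3)c2)Oc2cc(OCOC)cc(OCc3ccccc3)c21 | intermediate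
14 | 5-(benzyloxy)-2-[3-(benzyloxy)-4-(methoxymethoxy)phenyl]-3-hydroxy-7-(methoxymethoxy)-4H-chromen-4-one | O=c1c(O)c(-c2ccc(OCOC)c(OCc3ccccc3)c2)oc2cc(OCOC)cc(OCc3ccccc3)c12 | intermediate
15 | 5-(benzyloxy)-2-[3-(benzyloxy)-4-hydroxyphenyl]-3,7-dihydroxy-4H-chromen-4-one (3',5-di-O-benzylquercetin) | O=c1c(O)c(-c2ccc(O)c(OCc3ccccc3)c2)oc2cc(O)cc(OCc3ccccc3)c12 | intermediate
16 | 3',5-di-O-benzylquercetin 3,4',7-tris(hydrogen sulfate) | O=c1c(OS(=O)(=O)O)c(-c2ccc(OS(=O)(=O)O)c(OCc3ccccc3)c2)oc2cc(OS(=O)(=O)O)cc(OCc3ccccc3)c12 | intermediate
17 | quercetin 3,4',7-trisulfate | O=c1c(OS(=O)(=O)O)c(-c2ccc(OS(=O)(=O)O)c(O)c2)oc2cc(OS(=O)(=O)O)cc(O)c12 | target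

Total step count: 10. Longest linear sequence: 7 steps (1, 2, 3, 7, 8, 9, 10; the ring-B branch 4, 5, 6, 7, 8, 9, 10 is equally long).

Steps most likely to fail

Step 7. The aroylpalladium may be intercepted by diethylamine to give the amide, the ynone may close 5-exo to the aurone before the amine has added, and oxidative addition at the doubly ortho-substituted, electron-rich C–I bond may be slow enough for protodeiodination or CO-free coupling to compete. The fallback separates coupling from ring closure and keeps both the free phenol and the nucleophilic amine out of the palladium step. It sets out from 4 (with 8 and 9) and comes back at 12. Acetylation of 4 (Ac2O, pyridine) would give 3-(benzyloxy)-2-iodo-5-(methoxymethoxy)phenyl acetate F1. A carbonylative Sonogashira coupling of F1 with 8 under CO with a tertiary amine (PdCl2(PPh3)2, Et3N, toluene, 60–80 °C) would be stopped at the isolable 2-{3-[3-(benzyloxy)-4-(methoxymethoxy)phenyl]prop-2-ynoyl}-3-(benzyloxy)-5-(methoxymethoxy)phenyl acetate F2. Diethylamine in ethanol at room temperature would then add to the ynone, remove the acetate (10 and 11 as in the main route) and close the ring to 12.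

Step 8. The dioxirane may attack the benzylic C–H bonds of the benzyl ethers, the acetal C–H bonds or the electron-rich ring B before the deactivated C2=C3 bond is consumed, and the acid stage may start to remove the peri 5-O-benzyl ether. The fallback replaces electrophilic oxygen transfer by C3 metalation. It sets out from 12 and comes back at 14, which is then taken through the acid stage of step 8 to 15. Deprotonation of 12 at C3 with LDA (THF, −78 °C) and trapping with B(OMe)3 would give dimethyl [5-(benzyloxy)-2-[3-(benzyloxy)-4-(methoxymethoxy)phenyl]-7-(methoxymethoxy)-4-oxo-4H-chromen-3-yl]boronate F3, and oxidation of the C–B bond with H2O2/AcOH would give 14.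

Step 9. Sulfation may stall at the hydrogen-bonded, flanked 3-hydroxyl, giving di- and trisulfate mixtures that are hard to separate as salts, and the 3-O-sulfate may hydrolyse during work-up. The fallback introduces the sulfates as neutral, chromatographable diesters. It sets out from 15 and comes back at 16. Treatment of 15 with 2,2,2-trichloroethyl chlorosulfate (Et3N, DMAP, THF) would give 3',5-di-O-benzylquercetin 3,4',7-tris(2,2,2-trichloroethyl sulfate) F4, which is purified on silica. Reductive removal of the trichloroethyl groups (Zn, HCO2NH4, MeOH, rt) would give 16 after Na+ exchange.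

Further compounds
F1 | step 7 | 3-(benzyloxy)-2-iodo-5-(methoxymethoxy)phenyl acetate | CC(=O)Oc1cc(OCOC)cc(OCc2ccccc2)c1I
F2 | step 7 | 2-{3-[3-(benzyloxy)-4-(methoxymethoxy)phenyl]prop-2-ynoyl}-3-(benzyloxy)-5-(methoxymethoxy)phenyl acetate | CC(=O)Oc1cc(OCOC)cc(OCc2ccccc2)c1C(=O)C#Cc1ccc(OCOC)c(OCc2ccccc2)c1
F3 | step 8 | dimethyl [5-(benzyloxy)-2-[3-(benzyloxy)-4-(methoxymethoxy)phenyl]-7-(methoxymethoxy)-4-oxo-4H-chromen-3-yl]boronate | COB(OC)c1c(-c2ccc(OCOC)c(OCc3ccccc3)c2)oc2cc(OCOC)cc(OCc3ccccc3)c2c1=O
F4 | step 9 | 3',5-di-O-benzylquercetin 3,4',7-tris(2,2,2-trichloroethyl sulfate) | O=c1c(OS(=O)(=O)OCC(Cl)(Cl)Cl)c(-c2ccc(OS(=O)(=O)OCC(Cl)(Cl)Cl)c(OCc3ccccc3)c2)oc2cc(OS(=O)(=O)OCC(Cl)(Cl)Cl)cc(OCc3ccccc3)c12
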